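**Retrosynthetic overview**
- The strategy rests on the two identical arm ends. In each arm the veratryl carbinol carbon C7 (7R) sits next to C8 (8S), which carries a methyl group and the guaiacyl ether oxygen, and the two form an erythro (anti) pair. Both C7–aryl bonds are cut at once, giving a bis[(S)-2-aryloxypropanal] on the intact core and two 3,4-dimethoxyphenyl titanium nucleophiles.
- The two formyl groups come from primary alcohols carried as silyl ethers. C8 is bought as methyl (R)-lactate and inverted by Mitsunobu etherification of 4-bromo-2-methoxyphenol.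
- The core is a 2,5-diaryl-3,4-dimethyloxolane with the aryl groups 2,5-cis, the methyl groups 3,4-cis and each aryl trans to its neighbouring methyl. It is opened at a benzylic C–O bond to a 1,4-diol. The two aryl–C(O) bonds are then cut back to the bis-Weinreb amide of meso-2,3-dimethylsuccinic acid, which supplies C3 and C4.
- Ring order: the four benzene rings are bought. The oxolane is the only ring made (step 7), before the arms are finished. The key step closes no ring.

Key step: step 11

Remark: C7 and C8 are the carbinol and aryloxy carbons of each arm, and the core uses oxolane numbering. The core alone is meso and the two arms are identical and homochiral, so swapping the two ends gives the same compound and no step has to tell the halves apart.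

**Step 1**
Reactants: 1 4-bromo-2-methoxyphenol; 2 methyl (R)-lactate
Product: 3 methyl (S)-2-(4-bromo-2-methoxyphenoxy)propanoate
Conditions: PPh3, DIAD, THF, 0 °C → rt
Reagents that add atoms: none
Why: In this Mitsunobu etherification the phenol displaces the oxyphosphonium-activated secondary hydroxyl by SN2 with inversion, so the (R)-alcohol gives the (S)-aryloxy centre that becomes C8.

**Step 2**
Reactants: 3 methyl (S)-2-(4-bromo-2-methoxyphenoxy)propanoate
Product: 4 (S)-2-(4-bromo-2-methoxyphenoxy)propan-1-ol
Conditions: LiAlH4, THF, 0 °C; then Na2SO4·10H2O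
Reagents that add atoms: none
Why: Hydride reduction of the ester is fast at 0 °C, where the aryl bromide is inert and the α-centre is not enolised.

**Step 3**
Reactants: 4 (S)-2-(4-bromo-2-methoxyphenoxy)propan-1-ol
Product: 5 (S)-[2-(4-bromo-2-methoxyphenoxy)propoxy](tert-butyl)diphenylsilane
Conditions: TBDPSCl, imidazole, CH2Cl2, rt
Reagents that add atoms: tert-butyl(chloro)diphenylsilane (TBDPSCl), CC(C)(C)[Si](Cl)(c1ccccc1)c1ccccc1
Why: This is a standard imidazole-promoted silylation of a primary alcohol, and TBDPS is chosen because it tolerates n-BuLi, LiAlH4 and the acid of step 7.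

**Step 4**
Reactants: 6 meso-2,3-dimethylsuccinic acid
Product: 7 meso-N1,N4-dimethoxy-N1,N4,2,3-tetramethylbutanediamide (bis-Weinreb amide)
Conditions: MeNH(OMe)·HCl, EDC·HCl, HOBt (cat.), N-methylmorpholine, CH2Cl2, 0 °C → rt
Reagents that add atoms: N,O-dimethylhydroxylamine hydrochloride, CNOC.Cl
Why: In this carbodiimide/HOBt amide coupling the amine is present from the start, so any cyclic anhydride formed from the 1,4-diacid is opened and the freed acid re-activated, while the mild base and temperature leave the two α-centres in their meso relationship.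

**Step 5**
Reactants: 5 (S)-[2-(4-bromo-2-methoxyphenoxy)propoxy](tert-butyl)diphenylsilane (2.3 equiv); 7 meso bis-Weinreb amide
Product: 10 (2R,3S)-2,3-dimethyl-1,4-bis{3-methoxy-4-[(S)-1-(tert-butyldiphenylsilyloxy)propan-2-yloxy]phenyl}butane-1,4-dione, via aryllithium 8 (not isolated), via dilithium bis-hemiaminal adduct 9 (not isolated)
Conditions: n-BuLi (2.2 equiv), THF, −78 °C; then 7, −78 → −10 °C; AcOH, −78 °C
Reagents that add atoms: n-butyllithium, [Li]CCCC (lithium of 8 and 9 only; nothing of it stays in 10)
Why: Bromine–lithium exchange outruns ortho-metalation at −78 °C, and the Weinreb ketone synthesis holds each aryl adduct as a five-membered lithium chelate until the quench, which rules out over-addition, keeps the methyl-bearing centres next to a non-enolisable carbon and lets cold acetic acid release the meso-type diketone without contact with base.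

**Step 6**
Reactants: 10 meso-type 1,4-diketone
Product: 11 (2R,3S)-2,3-dimethyl-1,4-bis{3-methoxy-4-[(S)-1-(tert-butyldiphenylsilyloxy)propan-2-yloxy]phenyl}butane-1,4-diol (C1 and C4 carbinols as an epimer mixture)
Conditions: LiAlH4, THF, −78 → 0 °C; then Na2SO4·10H2O
Reagents that add atoms: none
Why: Hydride reduction of the two aryl ketones is fast under aprotic conditions so the α-centres are not epimerised; Felkin–Anh attack favours the carbinol configuration that maps onto the aryl/methyl-trans oxolane, but the epimer composition does not matter because step 7 passes through benzylic cations.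

**Step 7**
Reactants: 11 1,4-diol
Product: 12 (2R,3R,4S,5S)-2,5-bis{3-methoxy-4-[(S)-1-(tert-butyldiphenylsilyloxy)propan-2-yloxy]phenyl}-3,4-dimethyloxolane (aryl groups 2,5-cis; methyl groups 3,4-cis; each aryl trans to the neighbouring methyl)
Conditions: p-TsOH·H2O (10 mol %), CH2Cl2 (0.01 M), rt
Reagents that add atoms: none
Why: Acid-catalysed SN1 cyclodehydration (5-exo-trig capture of a p-alkoxybenzyl cation by the remote hydroxyl) closes the oxolane, and because the p-alkoxybenzylic C–O bonds of the product ionise reversibly under the same acid, C2 and C5 should settle under thermodynamic control with each aryl trans to its neighbouring methyl, while the cis-methyl pair C3/C4 inherited from 6 is untouched and the TBDPS ethers tolerate catalytic sulfonic acid in an aprotic solvent.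

**Step 8**
Reactants: 12 oxolane bis-silyl ether
Product: 13 (2S,2'S)-2,2'-{[(2R,3R,4S,5S)-3,4-dimethyloxolane-2,5-diyl]bis[(2-methoxy-4,1-phenylene)oxy]}bis(propan-1-ol)
Conditions: Bu4NF, THF, rt
Reagents that add atoms: none
Why: Fluoride-driven desilylation is powered by the strong Si–F bond, and nothing else in 12 is sensitive to fluoride or mild base.

**Step 9**
Reactants: 13 oxolane bis(primary alcohol)
Product: 14 (2S,2'S)-2,2'-{[(2R,3R,4S,5S)-3,4-dimethyloxolane-2,5-diyl]bis[(2-methoxy-4,1-phenylene)oxy]}dipropanal
Conditions: Dess–Martin periodinane, NaHCO3, CH2Cl2, 0 °C → rt; used without chromatography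
Reagents that add atoms: none
Why: The Dess–Martin oxidation runs near neutrality at or below room temperature, stops at the aldehyde and is a usual choice for configurationally labile α-heteroatom aldehydes, so both C8 centres should be kept.

**Step 10**
Reactants: 15 4-bromo-1,2-dimethoxybenzene
Product: 17 3,4-dimethoxyphenyltitanium triisopropoxide (THF/hexane solution used directly), via 3,4-dimethoxyphenyllithium 16 (not isolated)
Conditions: n-BuLi, THF, −78 °C; then ClTi(OiPr)3 (1.05 equiv), −78 → −40 °C
Reagents that add atoms: n-butyllithium, [Li]CCCC (lithium of 16 only); chlorotitanium triisopropoxide, CC(C)O[Ti](Cl)(OC(C)C)OC(C)C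
Why: Bromine–lithium exchange followed by salt metathesis (transmetalation) gives an aryl reagent of low basicity and low Lewis acidity, and the slight excess of the titanium chloride ensures that no free aryllithium remains.

**Step 11**
Reactants: 14 core bis[(S)-2-aryloxypropanal]; 17 3,4-dimethoxyphenyltitanium triisopropoxide (3 equiv, two consumed)
Product: 19 target CNP0116650.10 with both arms (7R,8S), via bis-titanium alkoxide 18 (not isolated)
Conditions: THF, −78 → −20 °C; then H2O
Reagents that add atoms: none
Why: After weak O→Ti coordination the aryl group moves from tetravalent titanium to the formyl carbon through a compact cyclic transition state, giving the titanium alkoxide 18 that water cleaves to the carbinol; this is the known non-chelation-controlled addition of organotitanium triisopropoxides to α-alkoxy aldehydes, run here twice in one flask, and no ring is closed. Each new C7 centre is controlled only by its neighbouring C8 (1,2-induction): in the polar Felkin–Anh arrangement the C8–OAr bond, the best σ* acceptor, stands perpendicular to the C=O plane and anti to the incoming aryl group, which follows the Bürgi–Dunitz line past the C8 hydrogen while the C8 methyl lies next to the carbonyl oxygen, so the (S)-aldehyde gives the 7R carbinol, that is the erythro 7R,8S pair, and the Cornforth dipole model predicts the same face. The selectivity needed is Felkin–Anh over Cram-chelate attack, and it is secured by the three isopropoxide donors, which leave titanium too weakly Lewis acidic and too crowded to bind the aldehyde oxygen together with the C8 ether oxygen or the adjacent guaiacyl methoxy oxygen, and by the poor donor ability of an aryl ether oxygen. The reagent is barely basic, so the acidic C8–H of the α-aryloxy aldehyde should stay in place at low temperature and C8 keeps its configuration. The two formyl groups sit far apart on the para positions of the two guaiacyl rings, so they react independently, the core centres play no part, and the per-arm selectivity counts twice in the product.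

**Compound list**
1 | 4-bromo-2-methoxyphenol | COc1cc(Br)ccc1O | starting material
2 | methyl (R)-lactate | C[C@@H](O)C(=O)OC | starting material
3 | methyl (S)-2-(4-bromo-2-methoxyphenoxy)propanoate | COC(=O)[C@H](C)Oc1ccc(Br)cc1OC | intermediate
4 | (S)-2-(4-bromo-2-methoxyphenoxy)propan-1-ol | OC[C@H](C)Oc1ccc(Br)cc1OC | intermediate
5 | (S)-[2-(4-bromo-2-methoxyphenoxy)propoxy](tert-butyl)diphenylsilane | CC(C)(C)[Si](c1ccccc1)(c1ccccc1)OC[C@H](C)Oc1ccc(Br)cc1OC | intermediate
6 | meso-2,3-dimethylsuccinic acid | OC(=O)[C@@H](C)[C@@H](C)C(O)=O | starting material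
7 | meso bis-Weinreb amide of 6 | CON(C)C(=O)[C@@H](C)[C@@H](C)C(=O)N(C)OC | intermediate
8 | aryllithium from 5 | [Li]c1ccc(O[C@@H](C)CO[Si](c2ccccc2)(c2ccccc2)C(C)(C)C)c(OC)c1 | intermediate
9 | dilithium bis-hemiaminal adduct (hemiaminal carbons undefined) | CC(C)(C)[Si](c1ccccc1)(c1ccccc1)OC[C@H](C)Oc1ccc(cc1OC)C(O[Li])(N(C)OC)[C@@H](C)[C@@H](C)C(O[Li])(N(C)OC)c1ccc(O[C@@H](C)CO[Si](c2ccccc2)(c2ccccc2)C(C)(C)C)c(OC)c1 | intermediate
10 | meso-type 2,3-dimethyl-1,4-diaryl-1,4-diketone with two (S)-silyloxypropyl ether arms | CC(C)(C)[Si](c1ccccc1)(c1ccccc1)OC[C@H](C)Oc1ccc(cc1OC)C(=O)[C@@H](C)[C@@H](C)C(=O)c1ccc(O[C@@H](C)CO[Si](c2ccccc2)(c2ccccc2)C(C)(C)C)c(OC)c1 | intermediate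
11 | corresponding 1,4-diol, carbinol centres as epimer mixture | CC(C)(C)[Si](c1ccccc1)(c1ccccc1)OC[C@H](C)Oc1ccc(cc1OC)C(O)[C@@H](C)[C@@H](C)C(O)c1ccc(O[C@@H](C)CO[Si](c2ccccc2)(c2ccccc2)C(C)(C)C)c(OC)c1 | intermediate
12 | (2R,3R,4S,5S)-oxolane bis-TBDPS ether | CC(C)(C)[Si](c1ccccc1)(c1ccccc1)OC[C@H](C)Oc2ccc([C@H]3O[C@@H](c4ccc(O[C@@H](C)CO[Si](c5ccccc5)(c5ccccc5)C(C)(C)C)c(OC)c4)[C@H](C)[C@@H]3C)cc2OC | intermediate
13 | oxolane bis[(S)-2-aryloxypropan-1-ol] | OC[C@H](C)Oc2ccc([C@H]3O[C@@H](c4ccc(O[C@@H](C)CO)c(OC)c4)[C@H](C)[C@@H]3C)cc2OC | intermediate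
14 | oxolane bis[(S)-2-aryloxypropanal] | O=C[C@H](C)Oc2ccc([C@H]3O[C@@H](c4ccc(O[C@@H](C)C=O)c(OC)c4)[C@H](C)[C@@H]3C)cc2OC | intermediate
15 | 4-bromo-1,2-dimethoxybenzene | COc1ccc(Br)cc1OC | starting material
16 | 3,4-dimethoxyphenyllithium | COc1ccc([Li])cc1OC | intermediate
17 | 3,4-dimethoxyphenyltitanium triisopropoxide | COc1ccc([Ti](OC(C)C)(OC(C)C)OC(C)C)cc1OC | intermediate
18 | bis(triisopropoxytitanium) alkoxide of the target | COc1ccc([C@@H](O[Ti](OC(C)C)(OC(C)C)OC(C)C)[C@H](C)Oc2ccc([C@H]3O[C@@H](c4ccc(O[C@@H](C)[C@H](O[Ti](OC(C)C)(OC(C)C)OC(C)C)c5ccc(OC)c(OC)c5)c(OC)c4)[C@H](C)[C@@H]3C)cc2OC)cc1OC | intermediate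
19 | CNP0116650.10: (2R,3R,4S,5S)-oxolane core, both arms (1R,2S)-1-(3,4-dimethoxyphenyl)-1-hydroxypropan-2-yl ethers | COc1ccc([C@@H](O)[C@H](C)Oc2ccc([C@H]3O[C@@H](c4ccc(O[C@@H](C)[C@H](O)c5ccc(OC)c(OC)c5)c(OC)c4)[C@H](C)[C@@H]3C)cc2OC)cc1OC | target

**Totals**
Total step count: 11.
Longest linear sequence: 9 (steps 1, 2, 3, 5, 6, 7, 8, 9, 11).

**Steps most likely to fail**

**Step 11.**
- Risk: facial selectivity may be poor at one or both formyl groups, and any shortfall is felt twice. C8 may also erode through enolisation of the α-aryloxy aldehyde before addition.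
- Fallback: C7 is set by hydride delivery to a ketone instead of by induction in the C–C bond formation.
- From 14, commercial 3,4-dimethoxyphenylmagnesium bromide (THF, −78 °C) is added without regard to the face, giving the C7-epimeric bis-carbinol mixture F1.
- Dess–Martin oxidation converts both carbinols into the bis(α-aryloxy aryl ketone) F2.
- Chelation-controlled reduction with Zn(BH4)2 in Et2O at low temperature follows. Zinc ties the ketone oxygen to the C8 ether oxygen and hydride enters past the C8 hydrogen. This should give the erythro carbinols and returns to the route at 19.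

**Step 7.**
- Risk: equilibration at C2/C5 may be incomplete and leave aryl/methyl-cis isomers. Proton loss from the benzylic cation would scramble C3/C4. Friedel–Crafts closure onto the other electron-rich ring is also possible.
- Fallback: thermodynamic acid control is replaced by substrate-controlled reduction and a kinetic closure under basic conditions.
- From 10, the bulky hydride LiBH(s-Bu)3 (THF, −78 °C) should reduce both ketones in the Felkin–Anh sense to the stereodefined all-Felkin diol F3. Both of its carbinols already have the configuration of C2 and C5.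
- MsCl/Et3N (CH2Cl2, 0 °C) forms the benzylic monomesylate F4, which ionises at once.
- The remaining hydroxyl, whose centre is retained, captures the cation trans to the neighbouring methyl and gives 12 without any acid.

**Step 5.**
- Risk: the methyl-bearing centres may epimerise from meso to dl during addition, quench or purification. The reaction may also stall after the first addition at the crowded anionic mono-adduct.
- Fallback: the configuration of the diketone is made irrelevant.
- From 10 of any meso/dl composition, Paal–Knorr cyclodehydration (p-TsOH, toluene, reflux) gives the 2,5-diaryl-3,4-dimethylfuran F5.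
- The two faces of F5 are equivalent through its twofold axis.
- Hydrogenation (H2, Pd/C, EtOAc) adds all four hydrogens from one face and gives the all-cis oxolane F6, which re-creates the cis-methyl pair.
- Exposure to the catalytic acid of step 7 epimerises C2 and C5 to the aryl/methyl-trans isomer and rejoins the route at 12.

**Further compounds**
F1 | step 11 | C7-epimeric bis-carbinol mixture (C8 and core defined) | COc1ccc(C(O)[C@H](C)Oc2ccc([C@H]3O[C@@H](c4ccc(O[C@@H](C)C(O)c5ccc(OC)c(OC)c5)c(OC)c4)[C@H](C)[C@@H]3C)cc2OC)cc1OC
F2 | step 11 | bis[(S)-2-aryloxy-1-(3,4-dimethoxyphenyl)propan-1-one] on the oxolane core | COc1ccc(C(=O)[C@H](C)Oc2ccc([C@H]3O[C@@H](c4ccc(O[C@@H](C)C(=O)c5ccc(OC)c(OC)c5)c(OC)c4)[C@H](C)[C@@H]3C)cc2OC)cc1OC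
F3 | step 7 | stereodefined all-Felkin 1,4-diol | CC(C)(C)[Si](c1ccccc1)(c1ccccc1)OC[C@H](C)Oc1ccc(cc1OC)[C@@H](O)[C@@H](C)[C@@H](C)[C@@H](O)c1ccc(O[C@@H](C)CO[Si](c2ccccc2)(c2ccccc2)C(C)(C)C)c(OC)c1
F4 | step 7 | benzylic monomesylate of F3 | CC(C)(C)[Si](c1ccccc1)(c1ccccc1)OC[C@H](C)Oc1ccc(cc1OC)[C@@H](OS(C)(=O)=O)[C@@H](C)[C@@H](C)[C@@H](O)c1ccc(O[C@@H](C)CO[Si](c2ccccc2)(c2ccccc2)C(C)(C)C)c(OC)c1
F5 | step 5 | 2,5-diaryl-3,4-dimethylfuran with both silyl ether arms | CC(C)(C)[Si](c1ccccc1)(c1ccccc1)OC[C@H](C)Oc1ccc(cc1OC)-c1oc(c(C)c1C)-c1ccc(O[C@@H](C)CO[Si](c2ccccc2)(c2ccccc2)C(C)(C)C)c(OC)c1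
F6 | step 5 | all-cis 2,5-diaryl-3,4-dimethyloxolane bis-silyl ether | CC(C)(C)[Si](c1ccccc1)(c1ccccc1)OC[C@H](C)Oc2ccc([C@@H]3O[C@H](c4ccc(O[C@@H](C)CO[Si](c5ccccc5)(c5ccccc5)C(C)(C)C)c(OC)c4)[C@H](C)[C@@H]3C)cc2OC
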